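**Retrosynthetic overview**
1. Cut the C18–O ester bond last: labdane alcohol 10 plus monocyclic hydroxy acid 16.
2. 10 comes from ketol 5: enoate by HWE, CH2OH from a C–Si bond, exocyclic alkene by elimination of the 8α-ol.
3. 5 comes from acyclic allylsilane 3 (made from farnesylacetone) in one chiral-acid cascade: ring A, then ring B, then a temporary pyran by ketone capture, opened on work-up.
4. 16 comes from ketol 13 (HWE, then asymmetric conjugate reduction for C3); 13 comes from geranylacetone by the same type of cyclization (cyclohexane, then temporary pyran, opened).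
5. Both halves start from achiral terpenoid ketones; the two cyclizations use the two antipodes of one catalyst.

Assumption: "IDPi" is a confined BINOL-derived N-triflyl imidodiphosphorimidate Brønsted acid prepared separately; (S,S)-IDPi here means the antipode that folds a polyprenyl chain into the natural (ambrox-type) series, (R,R)-IDPi its mirror image, and the sense is checked on the first run.

**Route**

Step 1
Reactants: 1 (5E,9E)-6,10,14-trimethylpentadeca-5,9,13-trien-2-one (farnesylacetone)
Product: 2 (5E,9E,13E)-15-hydroxy-6,10,14-trimethylpentadeca-5,9,13-trien-2-one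
Conditions: SeO2 (0.3 equiv), t-BuOOH, salicylic acid (cat.), CH2Cl2, 0 °C to rt, stopped at partial conversion, 1 recycled
Reagents that add atoms: tert-butyl hydroperoxide CC(C)(C)OO; selenium dioxide (catalytic oxygen relay) O=[Se]=O
Why: Catalytic SeO2 allylic oxidation (ene reaction, then [2,3]-shift) hydroxylates the E-methyl of the terminal isopropylidene, the most accessible trisubstituted alkene, and gives an achiral E-allylic alcohol.

Step 2
Reactants: 2 (5E,9E,13E)-15-hydroxy-6,10,14-trimethylpentadeca-5,9,13-trien-2-one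
Product: 3 (5E,9E,13E)-15-[dimethyl(phenyl)silyl]-6,10,14-trimethylpentadeca-5,9,13-trien-2-one
Conditions: PhMe2Si–SiMe2Ph, [Pd(MeCN)4](BF4)2 (5 mol %), DMSO/MeOH, 50 °C
Reagents that add atoms: 1,1,2,2-tetramethyl-1,2-diphenyldisilane C[Si](C)(c1ccccc1)[Si](C)(C)c1ccccc1
Why: Pd-catalysed allylic C–OH silylation with a disilane runs through a π-allyl-palladium and puts silicon on the unhindered CH2 terminus, giving the linear E-allylsilane with the ketone untouched.

Step 3
Reactants: 3 (5E,9E,13E)-15-[dimethyl(phenyl)silyl]-6,10,14-trimethylpentadeca-5,9,13-trien-2-one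
Product: 5 4-[(1R,2R,4aR,5R,8aS)-5-{[dimethyl(phenyl)silyl]methyl}-2-hydroxy-2,5,8a-trimethyldecahydronaphthalen-1-yl]butan-2-one, via silyl sclareol-oxide enol ether 4 (not isolated)
Conditions: (S,S)-IDPi (3 mol %), (CF3)3COH/CHCl3, −40 °C; then 1 M HCl, THF, 0 °C
Reagents that add atoms: water O
Why: Proposed new method: the allylsilane is the most basic C=C of 3 (β-silicon effect), so the chiral acid protonates its γ-carbon selectively; the β-silyl cation keeps its silicon because the confined phosphorimidate anion and the fluorinated alcohol are non-nucleophilic, and it is trapped anti to Si by the next alkene in a chair–chair cascade (CH2SiMe2Ph equatorial sets C4, catalyst-controlled folding sets C5, C9 and C10, the ketone oxygen closes on C8 from the α face); the closest known reactions are the IDPi-catalysed hydroxyl-terminated asymmetric polyene cyclization and the acid-catalysed silyl-retentive cyclization of hydroxy allylsilanes.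

Step 4
Reactants: 5 4-[(1R,2R,4aR,5R,8aS)-5-{[dimethyl(phenyl)silyl]methyl}-2-hydroxy-2,5,8a-trimethyldecahydronaphthalen-1-yl]butan-2-one
Product: 6 methyl (2E)-5-[(1R,2R,4aR,5R,8aS)-5-{[dimethyl(phenyl)silyl]methyl}-2-hydroxy-2,5,8a-trimethyldecahydronaphthalen-1-yl]-3-methylpent-2-enoate
Conditions: (MeO)2P(O)CH2CO2Me, NaH, THF, 0 °C to 40 °C; E isomer separated on silica
Reagents that add atoms: trimethyl phosphonoacetate COC(=O)CP(=O)(OC)OC
Why: Horner–Wadsworth–Emmons olefination of the methyl ketone gives mainly the E-enoate (about 4:1, separable), as in the same reaction of the sclareol-derived ketol; no stereocentre is touched.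

Step 5
Reactants: 6 methyl (2E)-5-[(1R,2R,4aR,5R,8aS)-5-{[dimethyl(phenyl)silyl]methyl}-2-hydroxy-2,5,8a-trimethyldecahydronaphthalen-1-yl]-3-methylpent-2-enoate
Product: 7 methyl (2E)-5-[(1R,2R,4aR,5R,8aS)-2-hydroxy-5-(hydroxymethyl)-2,5,8a-trimethyldecahydronaphthalen-1-yl]-3-methylpent-2-enoate (methyl 8α,18-dihydroxylabd-13E-en-15-oate)
Conditions: KBr, AcOOH, NaOAc, AcOH, 0 °C to rt
Reagents that add atoms: peracetic acid CC(=O)OO
Why: Fleming–Tamao oxidation (ipso-bromodesilylation of the phenyl group, then peroxide-induced C-to-O shift with retention) turns CH2–Si into CH2–OH while the only alkene present is the electron-poor enoate.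

Step 6
Reactants: 7 methyl 8α,18-dihydroxylabd-13E-en-15-oate
Product: 10 methyl (2E)-5-[(1S,4aR,5R,8aR)-5-(hydroxymethyl)-5,8a-dimethyl-2-methylidenedecahydronaphthalen-1-yl]-3-methylpent-2-enoate (methyl 18-hydroxylabda-8(17),13E-dien-15-oate), via 18-O-TMS diol 8 (not isolated), via 18-O-TMS exocyclic alkene 9 (not isolated)
Conditions: TMSCl, Et3N, CH2Cl2, −40 °C (primary OH only), salts filtered off; Martin sulfurane, CH2Cl2, −20 to 0 °C; then K2CO3, MeOH, rt
Reagents that add atoms: none
Why: Martin sulfurane dehydration of the equatorial tertiary 8α-ol can only find an anti-periplanar hydrogen on the axial methyl, so elimination gives the exocyclic 8(17)-alkene, while the neopentyl primary hydroxyl is masked in the same flask as a TMS ether that falls off on methanolysis.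

Step 7
Reactants: 11 (5E)-6,10-dimethylundeca-5,9-dien-2-one (geranylacetone)
Product: 13 4-[(1R,2R)-2-hydroxy-2,6,6-trimethylcyclohexyl]butan-2-one, via bicyclic enol ether 12 (not isolated)
Conditions: (R,R)-IDPi (3 mol %), (CF3)3COH/CHCl3, −40 °C; then 1 M HCl, THF, 0 °C
Reagents that add atoms: water O
Why: Proposed new method: this is the silicon-free parent of step 3, in which the chiral acid protonates the terminal alkene, the E-alkene closes the cyclohexane through a chair and the ketone oxygen adds anti (side chain and C–O trans, both centres set by the catalyst), the enol ether then being hydrolysed; the closest known reactions are the IDPi-catalysed hydroxyl-terminated polyene cyclization and the racemic Brønsted-acid cyclization of geranylacetone to this enol ether.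

Step 8
Reactants: 13 4-[(1R,2R)-2-hydroxy-2,6,6-trimethylcyclohexyl]butan-2-one
Product: 14 methyl (2E)-5-[(1R,2R)-2-hydroxy-2,6,6-trimethylcyclohexyl]-3-methylpent-2-enoate
Conditions: (MeO)2P(O)CH2CO2Me, NaH, THF, 0 °C to 40 °C; E isomer separated on silica
Reagents that add atoms: trimethyl phosphonoacetate COC(=O)CP(=O)(OC)OC
Why: Horner–Wadsworth–Emmons olefination of the methyl ketone gives the E-enoate as the major, separable isomer, and geometric purity matters because E and Z would give opposite C3 epimers in step 9.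

Step 9
Reactants: 14 methyl (2E)-5-[(1R,2R)-2-hydroxy-2,6,6-trimethylcyclohexyl]-3-methylpent-2-enoate
Product: 15 methyl (3S)-5-[(1R,2R)-2-hydroxy-2,6,6-trimethylcyclohexyl]-3-methylpentanoate
Conditions: Cu(OAc)2·H2O (3 mol %), (R)-DTBM-SEGPHOS (3 mol %), (EtO)2MeSiH, t-BuOH, toluene, 0 °C to rt; then NH4F, MeOH
Reagents that add atoms: none
Why: Ligand-controlled CuH asymmetric 1,4-reduction of the β,β-disubstituted E-enoate sets C3 independently of the remote ring centres (the ligand antipode that gives 3S is confirmed on the first run; the other antipode gives 3R).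

Step 10
Reactants: 15 methyl (3S)-5-[(1R,2R)-2-hydroxy-2,6,6-trimethylcyclohexyl]-3-methylpentanoate
Product: 16 (3S)-5-[(1R,2R)-2-hydroxy-2,6,6-trimethylcyclohexyl]-3-methylpentanoic acid
Conditions: LiOH·H2O, THF/MeOH/H2O, rt; then 1 M HCl
Reagents that add atoms: lithium hydroxide [Li+].[OH-]
Why: Simple ester saponification; C3 is β to the carbonyl and cannot epimerize.

Step 11
Reactants: 10 methyl 18-hydroxylabda-8(17),13E-dien-15-oate; 16 (3S)-5-[(1R,2R)-2-hydroxy-2,6,6-trimethylcyclohexyl]-3-methylpentanoic acid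
Product: 17 target CNP0174687.1 (18-O-acyl ester of 10 with 16)
Conditions: DIC, DMAP (0.3 equiv), CH2Cl2, 0 °C to rt
Reagents that add atoms: none
Why: Steglich esterification acylates the primary neopentyl alcohol of 10, while the hindered tertiary hydroxyl of 16 and the methyl ester do not react.

**Compound list**
1 | (5E,9E)-6,10,14-trimethylpentadeca-5,9,13-trien-2-one (farnesylacetone) | CC(=O)CC/C=C(\C)CC/C=C(\C)CCC=C(C)C | starting material
2 | (5E,9E,13E)-15-hydroxy-6,10,14-trimethylpentadeca-5,9,13-trien-2-one | CC(=O)CC/C=C(\C)CC/C=C(\C)CC/C=C(\C)CO | intermediate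
3 | (5E,9E,13E)-15-[dimethyl(phenyl)silyl]-6,10,14-trimethylpentadeca-5,9,13-trien-2-one | CC(=O)CC/C=C(\C)CC/C=C(\C)CC/C=C(\C)C[Si](C)(C)c1ccccc1 | intermediate
4 | 18-[dimethyl(phenyl)silyl]-8α,13-epoxy-14,15-dinorlabd-12-ene (silyl sclareol-oxide enol ether) | C[C@@]12CC[C@H]3[C@](C)(C[Si](C)(C)c4ccccc4)CCC[C@]3(C)[C@H]1CC=C(C)O2 | intermediate
5 | 4-[(1R,2R,4aR,5R,8aS)-5-{[dimethyl(phenyl)silyl]methyl}-2-hydroxy-2,5,8a-trimethyldecahydronaphthalen-1-yl]butan-2-one | C[C@@]1(O)CC[C@H]2[C@](C)(C[Si](C)(C)c3ccccc3)CCC[C@]2(C)[C@H]1CCC(C)=O | intermediate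
6 | methyl 18-[dimethyl(phenyl)silyl]-8α-hydroxylabd-13E-en-15-oate | C[C@@]1(O)CC[C@H]2[C@](C)(C[Si](C)(C)c3ccccc3)CCC[C@]2(C)[C@H]1CC/C(C)=C/C(=O)OC | intermediate
7 | methyl 8α,18-dihydroxylabd-13E-en-15-oate | C[C@@]1(O)CC[C@H]2[C@](C)(CO)CCC[C@]2(C)[C@H]1CC/C(C)=C/C(=O)OC | intermediate
8 | methyl 8α-hydroxy-18-(trimethylsilyloxy)labd-13E-en-15-oate | C[C@@]1(O)CC[C@H]2[C@](C)(CO[Si](C)(C)C)CCC[C@]2(C)[C@H]1CC/C(C)=C/C(=O)OC | intermediate
9 | methyl 18-(trimethylsilyloxy)labda-8(17),13E-dien-15-oate | C=C1CC[C@H]2[C@](C)(CO[Si](C)(C)C)CCC[C@]2(C)[C@H]1CC/C(C)=C/C(=O)OC | intermediate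
10 | methyl (2E)-5-[(1S,4aR,5R,8aR)-5-(hydroxymethyl)-5,8a-dimethyl-2-methylidenedecahydronaphthalen-1-yl]-3-methylpent-2-enoate | C=C1CC[C@H]2[C@](C)(CO)CCC[C@]2(C)[C@H]1CC/C(C)=C/C(=O)OC | intermediate
11 | (5E)-6,10-dimethylundeca-5,9-dien-2-one (geranylacetone) | CC(=O)CC/C=C(\C)CCC=C(C)C | starting material
12 | (4aR,8aR)-2,5,5,8a-tetramethyl-4a,5,6,7,8,8a-hexahydro-4H-chromene | CC1=CC[C@@H]2C(C)(C)CCC[C@@]2(C)O1 | intermediate
13 | 4-[(1R,2R)-2-hydroxy-2,6,6-trimethylcyclohexyl]butan-2-one | CC(=O)CC[C@@H]1C(C)(C)CCC[C@@]1(C)O | intermediate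
14 | methyl (2E)-5-[(1R,2R)-2-hydroxy-2,6,6-trimethylcyclohexyl]-3-methylpent-2-enoate | COC(=O)/C=C(\C)CC[C@@H]1C(C)(C)CCC[C@@]1(C)O | intermediate
15 | methyl (3S)-5-[(1R,2R)-2-hydroxy-2,6,6-trimethylcyclohexyl]-3-methylpentanoate | COC(=O)C[C@@H](C)CC[C@@H]1C(C)(C)CCC[C@@]1(C)O | intermediate
16 | (3S)-5-[(1R,2R)-2-hydroxy-2,6,6-trimethylcyclohexyl]-3-methylpentanoic acid | OC(=O)C[C@@H](C)CC[C@@H]1C(C)(C)CCC[C@@]1(C)O | intermediate
17 | CNP0174687.1 | C=C1CC[C@H]2[C@](C)(COC(=O)C[C@@H](C)CC[C@@H]3C(C)(C)CCC[C@@]3(C)O)CCC[C@]2(C)[C@H]1CC/C(C)=C/C(=O)OC | target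

**Step count**
Total steps: 11. Longest linear sequence: 7 (steps 1–6 and 11).

**Three steps most likely to fail**

Step 3 (proposed new method). Protodesilylation may outrun ring closure, or the fold may be poorly controlled with the silyl initiator. The fallback uses known chemistry and runs from 2 back to 10. Sharpless asymmetric epoxidation of allylic alcohol 2 (Ti(OiPr)4, L-(+)-DET, TBHP, 4 Å sieves, −20 °C) gives the (13S,14S)-13,14-epoxy-15-hydroxy ketone F1. Titanocene(III)-catalysed radical epoxypolyene cyclization (Cp2TiCl2 cat., Mn, TMSCl, collidine, THF), which terminates as the exocyclic alkene, gives 3β,18-dihydroxy-14,15-dinorlabd-8(17)-en-13-one F2. HWE olefination gives methyl 3β,18-dihydroxylabda-8(17),13E-dien-15-oate F3. Thiocarbonyldiimidazole closes the 3,18-cyclic thionocarbonate F4. Bu3SnH/AIBN (Barton deoxygenation through the secondary C3 radical) gives the 18-O-[(tributylstannylthio)carbonyl] ester F5, and K2CO3/MeOH releases 10. Here the absolute sense comes from the epoxide stereocentre and the cascade is radical instead of cationic.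

Step 7 (proposed new method). The ketone may buffer the acid or the ee may be low for this short substrate. The fallback uses known chemistry and runs from 11 back to 13: racemic cyclization with ClSO3H in 2-nitropropane at −78 °C, aqueous acid, then preparative chiral SFC of the racemic ketol. This also makes the mirror-image enol ether ent-12 F6 in the flask and the mirror-image ketol ent-13 F7, which is set aside.

Step 6. The elimination may give some Δ7/Δ8 isomers (removable on AgNO3–silica), or the transient TMS protection may be incomplete. The fallback runs from 6 back to 10 and reverses the order of events. POCl3/pyridine on silane 6, which has no free primary hydroxyl, gives by classical anti E2 methyl 18-[dimethyl(phenyl)silyl]labda-8(17),13E-dien-15-oate F8. A nucleophilic, alkene-tolerant Tamao–Fleming oxidation (t-BuOOH, KH, NMP; then TBAF, 70 °C) then gives 10.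

**Further compounds**
F1 | step 3 | (13S,14S)-13,14-epoxy-15-hydroxy-6,10,14-trimethylpentadeca-5,9-dien-2-one | CC(=O)CC/C=C(\C)CC/C=C(\C)CC[C@@H]1O[C@@]1(C)CO
F2 | step 3 | 3β,18-dihydroxy-14,15-dinorlabd-8(17)-en-13-one | C=C1CC[C@H]2[C@](C)(CO)[C@@H](O)CC[C@]2(C)[C@H]1CCC(C)=O
F3 | step 3 | methyl 3β,18-dihydroxylabda-8(17),13E-dien-15-oate | C=C1CC[C@H]2[C@](C)(CO)[C@@H](O)CC[C@]2(C)[C@H]1CC/C(C)=C/C(=O)OC
F4 | step 3 | methyl 3β,18-(thiocarbonyldioxy)labda-8(17),13E-dien-15-oate (cyclic thionocarbonate) | C=C1CC[C@H]2[C@]3(C)COC(=S)O[C@H]3CC[C@]2(C)[C@H]1CC/C(C)=C/C(=O)OC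
F5 | step 3 | methyl 18-{[(tributylstannyl)sulfanyl]carbonyloxy}labda-8(17),13E-dien-15-oate | C=C1CC[C@H]2[C@](C)(COC(=O)S[Sn](CCCC)(CCCC)CCCC)CCC[C@]2(C)[C@H]1CC/C(C)=C/C(=O)OC
F6 | step 7 | (4aS,8aS)-2,5,5,8a-tetramethyl-4a,5,6,7,8,8a-hexahydro-4H-chromene (ent-12) | CC1=CC[C@H]2C(C)(C)CCC[C@]2(C)O1
F7 | step 7 | 4-[(1S,2S)-2-hydroxy-2,6,6-trimethylcyclohexyl]butan-2-one (ent-13) | CC(=O)CC[C@H]1C(C)(C)CCC[C@]1(C)O
F8 | step 6 | methyl 18-[dimethyl(phenyl)silyl]labda-8(17),13E-dien-15-oate | C=C1CC[C@H]2[C@](C)(C[Si](C)(C)c3ccccc3)CCC[C@]2(C)[C@H]1CC/C(C)=C/C(=O)OC
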